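The all-cis oxolane (O, C6, C7, C8, C9; kumausyne numbering) carries its acetate on C7 next to the ether carbon C6, the pattern left when a 3-acetyloxolane undergoes Baeyer–Villiger oxidation. Such a ketone is the product of a Prins–pinacol union. In one operation an acyclic allylic 1,2-diol (C1–C8 plus a sacrificial methyl carbinol carbon) and a 2-bromoaldehyde (C9–C15) condense: the C6 oxygen bonds to C9, the vinyl terminus C8 adds to C9, and a 1,2-shift joins C6 to C7 while the carbinol carbon is extruded as the acetyl group. The precursor is therefore a vinyl, propargyl diol and not a ring; the extruded carbon becomes the natural acetate.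

Key step: step 6

Remarks on the chemistry:
- Numbering used throughout: C1≡C2–C3=C4–C5–C6(O)–C7(OAc)–C8–C9(O)–C10(Br)–C11–C12=C13–C14–C15.
- Assumption: (2S,5S)-2,5-diphenylpyrrolidine is taken to deliver the (R)-bromoaldehyde, on the steric model in which the phenyl group next to the enamine carbon blocks one face. Should the sense be the opposite, the (2R,5R) catalyst is used instead.
- Diol 6 is used as a mixture of epimers at the tertiary carbinol carbon, because that carbon ends as the acetyl carbonyl.

Step 1
Reactants: 1 hex-5-yn-2-one; 2 nitrosobenzene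
Product: 3 (3R)-3-[(phenylamino)oxy]hex-5-yn-2-one
Conditions: L-proline (20 mol %), DMSO, rt, slow addition of 2 to 1 (3 equiv)
Reagents that add atoms: nitrosobenzene, O=Nc1ccccc1
Why: Proline-catalysed α-aminoxylation (O-selective nitroso aldol): the more substituted enamine attacks the nitroso oxygen, which is held by the carboxylic acid on one face, so L-proline should set the future C6 as R.

Step 2
Reactants: 3 (3R)-3-[(phenylamino)oxy]hex-5-yn-2-one; 4 vinylmagnesium bromide
Product: 6 (3RS,4R)-3-methylhept-1-en-6-yne-3,4-diol, via aminoxy carbinol 5 (not isolated)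
Conditions: CH2=CHMgBr (3.5 equiv), THF, −78 → −20 °C; then AcOH, Zn dust, 0 °C → rt
Reagents that add atoms: vinylmagnesium bromide, C=C[Mg]Br
Why: Grignard 1,2-addition to the α-oxygenated ketone, then reductive N–O cleavage with zinc in the same flask; the new carbinol centre forms as a mixture that does not matter (it becomes the acetyl carbonyl in step 6), and C4 is untouched.

Step 3
Reactants: 7 pent-1-en-3-ol; 8 triethyl orthoacetate
Product: 10 ethyl (4E)-hept-4-enoate, via ketene acetal 9 (not isolated)
Conditions: MeC(OEt)3 (excess), EtCO2H (cat.), 140 °C, distillation of EtOH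
Reagents that add atoms: triethyl orthoacetate, CCOC(C)(OCC)OCC
Why: Johnson–Claisen rearrangement; the chair transition state with the ethyl group equatorial should give the (E)-alkene with high selectivity.

Step 4
Reactants: 10 ethyl (4E)-hept-4-enoate
Product: 11 (4E)-hept-4-enal
Conditions: i-Bu2AlH (1.05 equiv), CH2Cl2, −78 °C; then aqueous potassium sodium tartrate
Reagents that add atoms: none
Why: Partial reduction of the ester; the tetrahedral aluminium hemiacetal is stable at −78 °C and releases the aldehyde only on work-up, and no stereocentre is formed.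

Step 5
Reactants: 11 (4E)-hept-4-enal; 12 4,4-dibromo-2,6-di-tert-butylcyclohexa-2,5-dien-1-one
Product: 13 (2R,4E)-2-bromohept-4-enal
Conditions: (2S,5S)-2,5-diphenylpyrrolidine (20 mol %), PhCO2H (20 mol %), H2O (2 equiv), CH2Cl2/pentane 1:1, −40 °C; cold filtration through silica, used at once
Reagents that add atoms: 4,4-dibromo-2,6-di-tert-butylcyclohexa-2,5-dien-1-one, CC(C)(C)C1=CC(Br)(Br)C=C(C(C)(C)C)C1=O
Why: Enamine-catalysed α-bromination of an aldehyde; the phenyl group next to the (E)-enamine carbon of the C2-symmetric amine blocks one face, so the mild bromine donor should set C10 as R, and the enamine is far more nucleophilic than the isolated alkene.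

Step 6
Reactants: 6 (3RS,4R)-3-methylhept-1-en-6-yne-3,4-diol; 13 (2R,4E)-2-bromohept-4-enal
Product: 15 1-[(2R,3R,5R)-5-[(1R,3E)-1-bromohex-3-en-1-yl]-2-(prop-2-yn-1-yl)oxolan-3-yl]ethan-1-one, via dioxolane acetal 14 (not isolated)
Conditions: CSA (5 mol %), MgSO4, CH2Cl2, 0 °C; then SnCl4 (2 equiv), −78 → −25 °C
Reagents that add atoms: none
Why: Acid-catalysed acetalisation gives dioxolane 14, which SnCl4 opens at the tertiary allylic oxygen to the (E)-oxocarbenium ion on the C6 oxygen (this is the O–C9 bond); the vinyl terminus C8 then adds to C9 in a 6-endo-trig Prins closure through a chair, and the C7 cation is quenched by a pinacol 1,2-shift of C6 from the carbinol carbon to C7, which contracts the oxane to the oxolane and unmasks the acetyl group. The closest known reaction is the Prins–pinacol synthesis of 3-acyltetrahydrofurans from allylic 1,2-diols and aldehydes, applied here to a 2-bromoaldehyde. The oxolane is thus closed by a 6-endo Prins cyclisation followed by a suprafacial ring-contracting shift, not by a direct five-membered closure. C9 is set by the chair in which the bromoalkyl and propargyl groups are both equatorial (2,5-cis), C7 by migration of C6 onto the cation face it already occupies (acetyl cis to both side chains), C6 is carried over from the diol with retention as the migrating carbon, and C10 comes unchanged from the aldehyde. The step needs the vinyl group to react in preference to the alkyne and the C12=C13 alkene, and needs C7 and C10 not to epimerise: only the vinyl group reaches the oxocarbenium carbon through a six-membered chair and its cation is captured at once by the adjacent carbinol, whereas the alkyne would give a vinyl cation and the remote alkene a four-membered or strained five-membered ring, and a non-basic Lewis acid at low temperature should keep the kinetic all-cis ketone and the bromide intact.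

Step 7
Reactants: 15 1-[(2R,3R,5R)-5-[(1R,3E)-1-bromohex-3-en-1-yl]-2-(prop-2-yn-1-yl)oxolan-3-yl]ethan-1-one; 16 bis(trimethylsilyl) peroxide
Product: 17 (2R,3R,5R)-5-[(1R,3E)-1-bromohex-3-en-1-yl]-2-(prop-2-yn-1-yl)oxolan-3-yl acetate
Conditions: (Me3SiO)2 (2 equiv), TMSOTf (0.2 equiv), CH2Cl2, −40 → 0 °C
Reagents that add atoms: bis(trimethylsilyl) peroxide, C[Si](C)(C)OO[Si](C)(C)C
Why: Baeyer–Villiger oxidation through a silylated Criegee adduct; the secondary ring carbon C7 migrates in preference to methyl with retention, so the C7 acetate keeps the all-cis configuration, and the silyl peroxide is not an epoxidising agent, so the alkene and alkyne should survive.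

Step 8
Reactants: 17 (2R,3R,5R)-5-[(1R,3E)-1-bromohex-3-en-1-yl]-2-(prop-2-yn-1-yl)oxolan-3-yl acetate; 18 Cp2Zr(H)Cl; 19 iodine
Product: 21 (2R,3R,5R)-5-[(1R,3E)-1-bromohex-3-en-1-yl]-2-[(2E)-3-iodoprop-2-en-1-yl]oxolan-3-yl acetate, via alkenylzirconocene 20 (not isolated)
Conditions: Cp2Zr(H)Cl (1.2 equiv), THF, 0 °C → rt, 20 min; then I2 (1.2 equiv), 0 °C
Reagents that add atoms: iodine, II
Why: Hydrozirconation adds Zr–H syn across the terminal alkyne with zirconium at the terminal carbon, and iodinolysis of the C–Zr bond goes with retention, so the (E)-iodoalkene results; the acetate, the secondary bromide and the internal alkene react much more slowly.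

Step 9
Reactants: 21 (2R,3R,5R)-5-[(1R,3E)-1-bromohex-3-en-1-yl]-2-[(2E)-3-iodoprop-2-en-1-yl]oxolan-3-yl acetate; 22 ethynylmagnesium bromide
Product: 23 trans-kumausyne, (2R,3R,5R)-5-[(1R,3E)-1-bromohex-3-en-1-yl]-2-[(2E)-pent-2-en-4-yn-1-yl]oxolan-3-yl acetate
Conditions: HC≡CMgBr (3 equiv), ZnBr2 (3 equiv), THF, 0 °C; then 21, Pd(PPh3)4 (5 mol %), THF, rt
Reagents that add atoms: ethynylmagnesium bromide, C#C[Mg]Br
Why: Negishi coupling: oxidative addition of the alkenyl iodide to zerovalent palladium, transmetalation from ethynylzinc bromide and reductive elimination keep the (E) geometry and give the free terminal enyne without a protecting group, under conditions that should leave the acetate and the secondary bromide untouched.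

Compound list
1 | hex-5-yn-2-one | CC(=O)CCC#C | starting material
2 | nitrosobenzene | O=Nc1ccccc1 | starting material
3 | (3R)-3-[(phenylamino)oxy]hex-5-yn-2-one | C#CC[C@@H](ONc1ccccc1)C(C)=O | intermediate
4 | vinylmagnesium bromide | C=C[Mg]Br | starting material
5 | (3RS,4R)-3-methyl-4-[(phenylamino)oxy]hept-1-en-6-yn-3-ol (not isolated) | C#CC[C@@H](ONc1ccccc1)C(C)(O)C=C | intermediate
6 | (3RS,4R)-3-methylhept-1-en-6-yne-3,4-diol | C#CC[C@@H](O)C(C)(O)C=C | intermediate
7 | pent-1-en-3-ol (racemic) | CCC(O)C=C | starting material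
8 | triethyl orthoacetate | CCOC(C)(OCC)OCC | starting material
9 | 3-[(1-ethoxyethenyl)oxy]pent-1-ene (not isolated) | C=CC(CC)OC(=C)OCC | intermediate
10 | ethyl (4E)-hept-4-enoate | CC/C=C/CCC(=O)OCC | intermediate
11 | (4E)-hept-4-enal | CC/C=C/CCC=O | intermediate
12 | 4,4-dibromo-2,6-di-tert-butylcyclohexa-2,5-dien-1-one | CC(C)(C)C1=CC(Br)(Br)C=C(C(C)(C)C)C1=O | starting material
13 | (2R,4E)-2-bromohept-4-enal | O=C[C@H](Br)C/C=C/CC | intermediate
14 | (5R)-2-[(1R,3E)-1-bromohex-3-en-1-yl]-4-ethenyl-4-methyl-5-(prop-2-yn-1-yl)-1,3-dioxolane, mixture at C2 and C4 (not isolated) | C#CC[C@H]1OC(OC1(C)C=C)[C@H](Br)C/C=C/CC | intermediate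
15 | 1-[(2R,3R,5R)-5-[(1R,3E)-1-bromohex-3-en-1-yl]-2-(prop-2-yn-1-yl)oxolan-3-yl]ethan-1-one | C#CC[C@H]1O[C@@H]([C@H](Br)C/C=C/CC)C[C@H]1C(C)=O | intermediate
16 | bis(trimethylsilyl) peroxide | C[Si](C)(C)OO[Si](C)(C)C | starting material
17 | (2R,3R,5R)-5-[(1R,3E)-1-bromohex-3-en-1-yl]-2-(prop-2-yn-1-yl)oxolan-3-yl acetate | C#CC[C@H]1O[C@@H]([C@H](Br)C/C=C/CC)C[C@H]1OC(C)=O | intermediate
18 | Cp2Zr(H)Cl, bis(cyclopentadienyl)zirconium chloride hydride (rings drawn sigma-bonded) | [H][Zr](Cl)(C1C=CC=C1)C1C=CC=C1 | starting material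
19 | iodine | II | starting material
20 | (E)-alkenylzirconocene chloride from 17 (rings drawn sigma-bonded; not isolated) | Cl[Zr](/C=C/C[C@H]1O[C@@H]([C@H](Br)C/C=C/CC)C[C@H]1OC(C)=O)(C1C=CC=C1)C1C=CC=C1 | intermediate
21 | (2R,3R,5R)-5-[(1R,3E)-1-bromohex-3-en-1-yl]-2-[(2E)-3-iodoprop-2-en-1-yl]oxolan-3-yl acetate | I/C=C/C[C@H]1O[C@@H]([C@H](Br)C/C=C/CC)C[C@H]1OC(C)=O | intermediate
22 | ethynylmagnesium bromide | C#C[Mg]Br | starting material
23 | trans-kumausyne | C#C/C=C/C[C@H]1O[C@@H]([C@H](Br)C/C=C/CC)C[C@H]1OC(C)=O | target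

Total step count: 9. Longest linear sequence: 7 steps (steps 3 to 9, from pent-1-en-3-ol).

Steps most likely to fail

Step 6. The bromoaldehyde or its oxocarbenium ion may enolise and lose the C10 configuration, the oxocarbenium ion may be diverted by the alkyne or the side-chain alkene, the cation may be trapped by chloride before the pinacol shift, or the kinetic cis-acetyl centre may epimerise. The fallback sets out from 6 and returns at 17, and it moves the C10 stereocentre to after ring formation. Diol 6 is condensed with (benzyloxy)acetaldehyde under the conditions of step 6, which should give 1-[(2R,3R,5R)-5-[(benzyloxy)methyl]-2-(prop-2-yn-1-yl)oxolan-3-yl]ethan-1-one F1. Baeyer–Villiger oxidation with mCPBA/NaHCO3, safe here because no alkene is present, should give (2R,3R,5R)-5-[(benzyloxy)methyl]-2-(prop-2-yn-1-yl)oxolan-3-yl acetate F2. Debenzylation with BCl3 in CH2Cl2 at −78 °C should give (2R,3R,5R)-5-(hydroxymethyl)-2-(prop-2-yn-1-yl)oxolan-3-yl acetate F3, and Dess–Martin oxidation should give (2R,3R,5R)-5-formyl-2-(prop-2-yn-1-yl)oxolan-3-yl acetate F4. Addition of 3-(trimethylsilyl)pent-1-ene with BF3·OEt2 at −78 °C (allylsilane addition with allylic transposition, (E)-selective, Felkin–Anh control by the ring oxygen) should give (2R,3R,5R)-5-[(1S,3E)-1-hydroxyhex-3-en-1-yl]-2-(prop-2-yn-1-yl)oxolan-3-yl acetate F5. Appel bromination (CBr4, PPh3, 2,6-di-tert-butylpyridine, toluene, 70 °C) with inversion at C10 then gives 17.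

Step 5. The product can re-enter the enamine cycle and lose enantiomeric purity or take up a second bromine, and the bromine donor may attack the alkene. The fallback sets out from 10 and returns at 13, and it replaces catalyst control by an oxazolidinone auxiliary. Saponification of 10 (LiOH, THF/H2O) gives (4E)-hept-4-enoic acid F6. Acylation of lithiated (R)-4-benzyloxazolidin-2-one through the pivaloyl mixed anhydride gives (4R)-4-benzyl-3-[(4E)-hept-4-enoyl]-1,3-oxazolidin-2-one F7. Bromination of its boron enolate (Bu2BOTf, i-Pr2NEt; then NBS, −78 °C) on the face away from the benzyl group should give (4R)-4-benzyl-3-[(2R,4E)-2-bromohept-4-enoyl]-1,3-oxazolidin-2-one F8. Reductive removal of the auxiliary with LiBH4 in THF/H2O at 0 °C gives (2R,4E)-2-bromohept-4-en-1-ol F9, and Dess–Martin oxidation buffered with NaHCO3 gives 13, used at once.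

Step 7. The silyl peroxide may oxidise the hindered methyl ketone too slowly, and the Lewis acid may epimerise C7 before oxygen insertion. The fallback sets out from 15 and returns at 17, and it lets a peracid take both the ketone and the alkene and then restores the alkene. Excess mCPBA buffered with Na2HPO4 in CH2Cl2 should effect the Baeyer–Villiger oxidation and epoxidise C12=C13, giving (2R,3R,5R)-5-[(1R)-1-bromo-2-(trans-3-ethyloxiran-2-yl)ethyl]-2-(prop-2-yn-1-yl)oxolan-3-yl acetate F10 as a mixture of the two trans-epoxides. Stereospecific deoxygenation with Ph3P=Se and CF3CO2H in CH2Cl2, which proceeds with retention of alkene geometry, then returns the (E)-alkene and gives 17.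

Further compounds
F1 | step 6 | 1-[(2R,3R,5R)-5-[(benzyloxy)methyl]-2-(prop-2-yn-1-yl)oxolan-3-yl]ethan-1-one | C#CC[C@H]1O[C@@H](COCc2ccccc2)C[C@H]1C(C)=O
F2 | step 6 | (2R,3R,5R)-5-[(benzyloxy)methyl]-2-(prop-2-yn-1-yl)oxolan-3-yl acetate | C#CC[C@H]1O[C@@H](COCc2ccccc2)C[C@H]1OC(C)=O
F3 | step 6 | (2R,3R,5R)-5-(hydroxymethyl)-2-(prop-2-yn-1-yl)oxolan-3-yl acetate | C#CC[C@H]1O[C@@H](CO)C[C@H]1OC(C)=O
F4 | step 6 | (2R,3R,5R)-5-formyl-2-(prop-2-yn-1-yl)oxolan-3-yl acetate | C#CC[C@H]1O[C@@H](C=O)C[C@H]1OC(C)=O
F5 | step 6 | (2R,3R,5R)-5-[(1S,3E)-1-hydroxyhex-3-en-1-yl]-2-(prop-2-yn-1-yl)oxolan-3-yl acetate | C#CC[C@H]1O[C@@H]([C@@H](O)C/C=C/CC)C[C@H]1OC(C)=O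
F6 | step 5 | (4E)-hept-4-enoic acid | CC/C=C/CCC(=O)O
F7 | step 5 | (4R)-4-benzyl-3-[(4E)-hept-4-enoyl]-1,3-oxazolidin-2-one | CC/C=C/CCC(=O)N1[C@H](Cc2ccccc2)COC1=O
F8 | step 5 | (4R)-4-benzyl-3-[(2R,4E)-2-bromohept-4-enoyl]-1,3-oxazolidin-2-one | CC/C=C/C[C@@H](Br)C(=O)N1[C@H](Cc2ccccc2)COC1=O
F9 | step 5 | (2R,4E)-2-bromohept-4-en-1-ol | CC/C=C/C[C@@H](Br)CO
F10 | step 7 | (2R,3R,5R)-5-[(1R)-1-bromo-2-(trans-3-ethyloxiran-2-yl)ethyl]-2-(prop-2-yn-1-yl)oxolan-3-yl acetate (epoxide carbons left undefined: both trans-epoxides) | C#CC[C@H]1O[C@@H]([C@H](Br)CC2OC2CC)C[C@H]1OC(C)=O
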